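The route rests on the C5–C6 bond. The key step exploits the fact that C5 is the vinylic carbon of the Z-configured C4=C5 olefin on furanone carbon C3, while C6 is the allylic lactone carbinol next to ring-fusion carbon C7. A Nozaki–Hiyama–Kishi addition of the C5 iodoalkene to the C6 aldehyde forms this bond, the C6 stereocentre and the ten-membered carbocycle (nine-membered oxacycle through the furanone oxygen) in one operation. The precursor is an open-chain 3(2H)-furanone with the Z-iodopropenyl arm on C3, the C9 acetate, the C8 methacrylate and, on C7, the aldehyde and the methyl acrylate unit; lactonisation of the C6 hydroxyl onto that ester then gives the target.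

Key step: step 18

Remark: germacrane numbering of the target is used for all intermediates (C1 furanone carbonyl, C10 quaternary furanone carbon, C11–C13 acrylate, C12 ester carbonyl); C8′ is the extra dioxolane carbon that step 13 removes. Assumption: aldehyde 9 is distilled just before use because it oligomerises on storage, and aldehydes 4, 24 and 29 are used without storage.

Step 1
Reactants: 1 prop-2-yn-1-ol
Product: 3 (Z)-3-iodo-2-methylprop-2-en-1-ol, via vinylmagnesium alkoxide 2 (not isolated)
Conditions: MeMgBr (3 equiv), CuI (10 mol%), THF, −10 °C to rt; then I2, −10 °C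
Reagents that add atoms: methylmagnesium bromide, C[Mg]Br; iodine, II
Why: Copper-catalysed carbomagnesiation of the propargylic alkoxide puts methyl on C4 and magnesium on C5 in anti fashion through a five-membered magnesium chelate, and iodinolysis of the C–Mg bond with retention leaves iodine cis to the hydroxymethyl group (Z).

Step 2
Reactants: 3 (Z)-3-iodo-2-methylprop-2-en-1-ol
Product: 4 (Z)-3-iodo-2-methylprop-2-enal
Conditions: MnO2, CH2Cl2, rt, dark
Reagents that add atoms: none
Why: Allylic alcohol oxidation with activated MnO2 is neutral and heterogeneous, so the enal should form without loss of the C–I bond or of the Z geometry.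

Step 3
Reactants: 5 (tert-butyldimethylsilyloxy)acetaldehyde; 6 methyl acrylate
Product: 7 methyl 4-[(tert-butyldimethylsilyl)oxy]-3-hydroxy-2-methylidenebutanoate (racemic)
Conditions: DABCO (0.5 equiv), MeOH, rt
Reagents that add atoms: none
Why: Morita–Baylis–Hillman reaction of an activated α-alkoxy aldehyde with the amine-derived acrylate enolate, in which the carbinol centre needs no control because the next step removes it.

Step 4
Reactants: 7 methyl 4-[(tert-butyldimethylsilyl)oxy]-3-hydroxy-2-methylidenebutanoate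
Product: 8 methyl (Z)-2-(bromomethyl)-4-[(tert-butyldimethylsilyl)oxy]but-2-enoate
Conditions: NBS, Me2S, CH2Cl2, 0 °C to rt
Reagents that add atoms: N-bromosuccinimide, BrN1C(=O)CCC1=O
Why: The alcohol is activated as its alkoxysulfonium salt and bromide attacks the terminal methylene with allylic transposition (SN2′), which should give the conjugated ester with the silyloxymethyl group trans to the ester, as is usual for Morita–Baylis–Hillman alcohols.

Step 5
Reactants: 9 (S)-2,2-dimethyl-1,3-dioxolane-4-carbaldehyde; 10 ethyl 2-[bis(2,2,2-trifluoroethoxy)phosphoryl]propanoate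
Product: 12 ethyl (Z)-3-[(4R)-2,2-dimethyl-1,3-dioxolan-4-yl]-2-methylprop-2-enoate, via potassium phosphonate carbanion 11 (not isolated)
Conditions: KN(SiMe3)2, 18-crown-6, THF, −78 °C
Reagents that add atoms: none
Why: Still–Gennari olefination, in which the electron-poor trifluoroethyl phosphonate eliminates faster than its adducts equilibrate and so should give the Z ester with C8 cis to C1, the geometry that syn dihydroxylation needs for the 9,10 relationship of the target, while the low temperature protects the α-alkoxy aldehyde from epimerisation.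

Step 6
Reactants: 12 ethyl (Z)-3-[(4R)-2,2-dimethyl-1,3-dioxolan-4-yl]-2-methylprop-2-enoate
Product: 13 ethyl (2S,3S)-3-[(4S)-2,2-dimethyl-1,3-dioxolan-4-yl]-2,3-dihydroxy-2-methylpropanoate
Conditions: OsO4 (cat.), NMO, acetone/H2O, rt
Reagents that add atoms: osmium tetroxide, O=[Os](=O)(=O)=O (transfers the two oxygens); N-methylmorpholine N-oxide, C[N+]1([O-])CCOCC1 (restores them); water, O
Why: Osmium tetroxide dihydroxylation (Upjohn conditions) adds both hydroxyls syn to the Z olefin from the face anti to the allylic C8–O bond of the dioxolane, in the conformer fixed by allylic 1,3-strain, which should set C9 and C10 (both S) from the C8 centre of the chiral pool.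

Step 7
Reactants: 13 ethyl (2S,3S)-3-[(4S)-2,2-dimethyl-1,3-dioxolan-4-yl]-2,3-dihydroxy-2-methylpropanoate
Product: 14 (2S,3S)-3-[(4S)-2,2-dimethyl-1,3-dioxolan-4-yl]-2,3-dihydroxy-N-methoxy-N,2-dimethylpropanamide
Conditions: MeNHOMe·HCl, i-PrMgCl, THF, −20 to 0 °C
Reagents that add atoms: N,O-dimethylhydroxylamine hydrochloride, CNOC.Cl
Why: Weinreb amide formation by aminolysis of the ester with the magnesium amide made in the flask is assisted by the α-alkoxide and touches no stereocentre.

Step 8
Reactants: 14 (2S,3S)-3-[(4S)-2,2-dimethyl-1,3-dioxolan-4-yl]-2,3-dihydroxy-N-methoxy-N,2-dimethylpropanamide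
Product: 15 (3S,4S)-4-[(4S)-2,2-dimethyl-1,3-dioxolan-4-yl]-3,4-dihydroxy-3-methylbutan-2-one
Conditions: MeMgBr (excess), THF, 0 °C to rt
Reagents that add atoms: methylmagnesium bromide, C[Mg]Br
Why: Grignard addition to a Weinreb amide stops at the chelated tetrahedral intermediate, which releases the methyl ketone (C1 and C2) only on work-up, so over-addition and base-induced retro-aldol cleavage should not occur.

Step 9
Reactants: 15 (3S,4S)-4-[(4S)-2,2-dimethyl-1,3-dioxolan-4-yl]-3,4-dihydroxy-3-methylbutan-2-one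
Product: 16 (1S,2S)-1-[(4S)-2,2-dimethyl-1,3-dioxolan-4-yl]-2-hydroxy-2-methyl-3-oxobutyl acetate
Conditions: Ac2O, pyridine, DMAP (cat.), CH2Cl2, 0 °C
Reagents that add atoms: acetic anhydride, CC(=O)OC(C)=O
Why: Nucleophile-catalysed acetylation takes the secondary C9 hydroxyl and leaves the tertiary C10 hydroxyl, which installs the final acetate before any iodoalkene is present and blocks C9 from the later cyclodehydration.

Step 10
Reactants: 16 (1S,2S)-1-[(4S)-2,2-dimethyl-1,3-dioxolan-4-yl]-2-hydroxy-2-methyl-3-oxobutyl acetate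
Product: 17 (1S,2S)-1-[(4S)-2,2-dimethyl-1,3-dioxolan-4-yl]-2-methyl-3-oxo-2-[(triethylsilyl)oxy]butyl acetate
Conditions: TESOTf, 2,6-lutidine, CH2Cl2, −78 °C
Reagents that add atoms: triethylsilyl trifluoromethanesulfonate, CC[Si](CC)(CC)OS(=O)(=O)C(F)(F)F
Why: Silylation with a silyl triflate and a hindered base protects the tertiary alcohol at low temperature without enolising the ketone, which keeps this hydroxyl out of the boron aldol.

Step 11
Reactants: 17 (1S,2S)-1-[(4S)-2,2-dimethyl-1,3-dioxolan-4-yl]-2-methyl-3-oxo-2-[(triethylsilyl)oxy]butyl acetate; 4 (Z)-3-iodo-2-methylprop-2-enal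
Product: 19 β-hydroxy ketone with the new C2–C3 bond (both C3 epimers), via boron enolate 18 (not isolated)
Conditions: c-Hex2BCl, Et3N, Et2O, −78 to 0 °C; then 4, −78 to −20 °C; MeOH, pH 7 buffer, H2O2, 0 °C
Reagents that add atoms: none
Why: Boron-mediated aldol reaction of a methyl ketone whose only enolisable position is the C2 methyl group should add 1,2 to the enal while leaving the acetate, the silyl ether and the Z iodoalkene alone, and the configuration of the new carbinol is irrelevant because the next step oxidises it.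

Step 12
Reactants: 19 β-hydroxy ketone
Product: 22 (S)-[(4S)-2,2-dimethyl-1,3-dioxolan-4-yl]{(2S)-5-[(Z)-1-iodoprop-1-en-2-yl]-2-methyl-3-oxo-2,3-dihydrofuran-2-yl}methyl acetate, via silylated diketone 20 (not isolated), via hydroxy diketone 21 (not isolated)
Conditions: DMP, CH2Cl2, 0 °C to rt; then HF·pyridine, THF, 0 °C to rt
Reagents that add atoms: none
Why: Dess–Martin oxidation gives the 1,3-diketone and acidic desilylation frees the tertiary C10 hydroxyl, which adds 5-exo to the C3 carbonyl and loses water (acid cyclodehydration to the 3(2H)-furanone), while the acetylated C9 oxygen cannot compete and C10 keeps its configuration because none of its bonds is broken.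

Step 13
Reactants: 22 furanone acetonide
Product: 24 (1R)-1-{(2S)-5-[(Z)-1-iodoprop-1-en-2-yl]-2-methyl-3-oxo-2,3-dihydrofuran-2-yl}-2-oxoethyl acetate, via diol 23 (not isolated)
Conditions: H5IO6, EtOAc, rt
Reagents that add atoms: none
Why: Periodic acid hydrolyses the terminal acetonide and cleaves the resulting 1,2-diol in the same flask (glycol cleavage), which removes C8′ and leaves C8 as the aldehyde without touching C9.

Step 14
Reactants: 24 furanone α-acetoxy aldehyde; 8 methyl (Z)-2-(bromomethyl)-4-[(tert-butyldimethylsilyl)oxy]but-2-enoate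
Product: 26 homoallylic C8 alcohol (7S,8S,9S,10S), via allylzinc bromide 25 (not isolated)
Conditions: Zn dust, THF/sat. aq. NH4Cl, 0 °C to rt
Reagents that add atoms: none
Why: Barbier-type zinc allylation in which the allylzinc reacts at its substituted γ-terminus through a chair-like six-membered transition state, so that the γ-substituent cis to the metal-bearing methylene should give the 7,8-syn adduct, while attack anti to the C9–O bond (polar Felkin–Anh model) should set C8 anti to C9, and zinc in buffered aqueous THF leaves the iodoalkene, the furanone and the acetate alone.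

Step 15
Reactants: 26 homoallylic C8 alcohol
Product: 27 C8 methacrylate (7S,8S,9S,10S)
Conditions: methacryloyl chloride, i-Pr2NEt, CH2Cl2, 0 °C to rt
Reagents that add atoms: methacryloyl chloride, CC(=C)C(=O)Cl
Why: O-acylation with an acid chloride and a hindered, non-nucleophilic base esterifies the C8 hydroxyl without a nucleophilic amine that could add to the iodo-dienone or move the neighbouring acetate.

Step 16
Reactants: 27 C8 methacrylate
Product: 28 primary C6 alcohol (7S,8S,9S,10S)
Conditions: HF·pyridine, THF, 0 °C to rt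
Reagents that add atoms: none
Why: Fluoride-driven cleavage of the primary silyl ether under mildly acidic, non-basic conditions spares the esters and the iodoalkene, and the reaction is stopped before the free hydroxyl can lactonise onto the acrylate ester.

Step 17
Reactants: 28 primary C6 alcohol
Product: 29 seco iodoalkene aldehyde, methyl (3R,4S,5S)-5-acetoxy-3-formyl-5-{(2S)-5-[(Z)-1-iodoprop-1-en-2-yl]-2-methyl-3-oxo-2,3-dihydrofuran-2-yl}-4-(methacryloyloxy)-2-methylidenepentanoate
Conditions: DMP, NaHCO3, CH2Cl2, 0 °C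
Reagents that add atoms: none
Why: Buffered Dess–Martin oxidation is fast and neutral, which the C7 centre needs because it is α to the new aldehyde, allylic to the acrylate and next to a β-acyloxy group.

Step 18
Reactants: 29 seco iodoalkene aldehyde
Product: 31 macrocyclic C6 hydroxy acrylate ester (4Z,6R,7S,8S,9S,10S), via alkenylchromium dichloride 30 (not isolated)
Conditions: CrCl2 (10 equiv), NiCl2 (0.1 equiv), degassed DMSO/THF, rt, slow addition of 29 to about 2 mM
Reagents that add atoms: none
Why: Zerovalent nickel, formed from NiCl2 by divalent chromium, inserts into the C5–I bond of 29, the alkenyl group passes to trivalent chromium with retention of the Z geometry to give 30, and this oxophilic, weakly basic alkenylchromium adds 1,2 to the C6 aldehyde before the chromium alkoxide is hydrolysed on work-up. The closest known reaction type is the Nozaki–Hiyama–Kishi macrocyclisation of iodoalkene aldehydes, which has precedent for nine- and ten-membered rings in oxygen-bridged terpenoid frameworks. The single ring closure is exo-trig at the C6 carbonyl with the oxygen left outside the ring, 10-exo-trig for the carbocycle C1–C10 and 9-exo-trig for the oxacycle that runs through the furanone oxygen. The new C6 centre is controlled by the adjacent C7 centre: with the C11 acrylate branch anti to the incoming C5 and the bulky chromium-bound oxygen turned outwards beside H7, the 6R alcohol with H6 anti to H7 should be favoured. The step needs chemoselectivity for the aldehyde over the furanone ketone, three esters and two acrylates, which the organochromium reagent provides, and it needs ring closure to outrun dimerisation, which the Z iodoalkene fixed on the planar furanone, the short C7–C10 tether and high dilution should secure.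

Step 19
Reactants: 31 macrocyclic C6 hydroxy acrylate ester
Product: 32 target CNP0365569.2
Conditions: p-TsOH·H2O (cat.), CH2Cl2, rt
Reagents that add atoms: none
Why: Acid-catalysed lactonisation (intramolecular transesterification) of the C6 hydroxyl onto the C12 methyl ester closes the α-methylene γ-lactone with loss of methanol, and C6 and C7 keep the configurations set in step 18, so the 6,7-trans fusion follows.

Compound list
1 | prop-2-yn-1-ol (propargyl alcohol) | C#CCO | starting material
2 | bromomagnesium (Z)-3-(bromomagnesio)-2-methylprop-2-en-1-olate (magnesium cis to CH2O) | C/C(CO[Mg]Br)=C/[Mg]Br | intermediate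
3 | (Z)-3-iodo-2-methylprop-2-en-1-ol | I/C=C(/C)CO | intermediate
4 | (Z)-3-iodo-2-methylprop-2-enal | I/C=C(/C)C=O | intermediate
5 | (tert-butyldimethylsilyloxy)acetaldehyde | O=CCO[Si](C)(C)C(C)(C)C | starting material
6 | methyl acrylate | C=CC(=O)OC | starting material
7 | methyl 4-[(tert-butyldimethylsilyl)oxy]-3-hydroxy-2-methylidenebutanoate (racemic) | C=C(C(=O)OC)C(O)CO[Si](C)(C)C(C)(C)C | intermediate
8 | methyl (Z)-2-(bromomethyl)-4-[(tert-butyldimethylsilyl)oxy]but-2-enoate | COC(=O)/C(CBr)=C/CO[Si](C)(C)C(C)(C)C | intermediate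
9 | (S)-2,2-dimethyl-1,3-dioxolane-4-carbaldehyde | O=C[C@@H]1COC(C)(C)O1 | starting material
10 | ethyl 2-[bis(2,2,2-trifluoroethoxy)phosphoryl]propanoate | CCOC(=O)C(C)P(=O)(OCC(F)(F)F)OCC(F)(F)F | starting material
11 | potassium salt of the α-carbanion of 10 | [K+].CCOC(=O)[C-](C)P(=O)(OCC(F)(F)F)OCC(F)(F)F | intermediate
12 | ethyl (Z)-3-[(4R)-2,2-dimethyl-1,3-dioxolan-4-yl]-2-methylprop-2-enoate | CCOC(=O)/C(C)=C\[C@H]1OC(C)(C)OC1 | intermediate
13 | ethyl (2S,3S)-3-[(4S)-2,2-dimethyl-1,3-dioxolan-4-yl]-2,3-dihydroxy-2-methylpropanoate | CCOC(=O)[C@@](C)(O)[C@@H](O)[C@H]1OC(C)(C)OC1 | intermediate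
14 | (2S,3S)-3-[(4S)-2,2-dimethyl-1,3-dioxolan-4-yl]-2,3-dihydroxy-N-methoxy-N,2-dimethylpropanamide | CON(C)C(=O)[C@@](C)(O)[C@@H](O)[C@H]1OC(C)(C)OC1 | intermediate
15 | (3S,4S)-4-[(4S)-2,2-dimethyl-1,3-dioxolan-4-yl]-3,4-dihydroxy-3-methylbutan-2-one | CC(=O)[C@@](C)(O)[C@@H](O)[C@H]1OC(C)(C)OC1 | intermediate
16 | (1S,2S)-1-[(4S)-2,2-dimethyl-1,3-dioxolan-4-yl]-2-hydroxy-2-methyl-3-oxobutyl acetate | CC(=O)[C@@](C)(O)[C@@H](OC(C)=O)[C@H]1OC(C)(C)OC1 | intermediate
17 | (1S,2S)-1-[(4S)-2,2-dimethyl-1,3-dioxolan-4-yl]-2-methyl-3-oxo-2-[(triethylsilyl)oxy]butyl acetate | CC(=O)[C@@](C)(O[Si](CC)(CC)CC)[C@@H](OC(C)=O)[C@H]1OC(C)(C)OC1 | intermediate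
18 | dicyclohexylboron enolate of 17 (boron on the C1 oxygen, C1=C2 methylidene) | C=C(OB(C1CCCCC1)C1CCCCC1)[C@@](C)(O[Si](CC)(CC)CC)[C@@H](OC(C)=O)[C@H]1OC(C)(C)OC1 | intermediate
19 | (1S,2S,6Z)-1-[(4S)-2,2-dimethyl-1,3-dioxolan-4-yl]-5-hydroxy-7-iodo-2,6-dimethyl-3-oxo-2-[(triethylsilyl)oxy]hept-6-en-1-yl acetate (both epimers at the carbinol) | I/C=C(/C)C(O)CC(=O)[C@@](C)(O[Si](CC)(CC)CC)[C@@H](OC(C)=O)[C@H]1OC(C)(C)OC1 | intermediate
20 | (1S,2S,6Z)-1-[(4S)-2,2-dimethyl-1,3-dioxolan-4-yl]-7-iodo-2,6-dimethyl-3,5-dioxo-2-[(triethylsilyl)oxy]hept-6-en-1-yl acetate | I/C=C(/C)C(=O)CC(=O)[C@@](C)(O[Si](CC)(CC)CC)[C@@H](OC(C)=O)[C@H]1OC(C)(C)OC1 | intermediate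
21 | (1S,2S,6Z)-1-[(4S)-2,2-dimethyl-1,3-dioxolan-4-yl]-2-hydroxy-7-iodo-2,6-dimethyl-3,5-dioxohept-6-en-1-yl acetate | I/C=C(/C)C(=O)CC(=O)[C@@](C)(O)[C@@H](OC(C)=O)[C@H]1OC(C)(C)OC1 | intermediate
22 | (S)-[(4S)-2,2-dimethyl-1,3-dioxolan-4-yl]{(2S)-5-[(Z)-1-iodoprop-1-en-2-yl]-2-methyl-3-oxo-2,3-dihydrofuran-2-yl}methyl acetate | I/C=C(/C)C1=CC(=O)[C@@](C)(O1)[C@@H](OC(C)=O)[C@H]2OC(C)(C)OC2 | intermediate
23 | (1S,2S)-2,3-dihydroxy-1-{(2S)-5-[(Z)-1-iodoprop-1-en-2-yl]-2-methyl-3-oxo-2,3-dihydrofuran-2-yl}propyl acetate | I/C=C(/C)C1=CC(=O)[C@@](C)(O1)[C@@H](OC(C)=O)[C@@H](O)CO | intermediate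
24 | (1R)-1-{(2S)-5-[(Z)-1-iodoprop-1-en-2-yl]-2-methyl-3-oxo-2,3-dihydrofuran-2-yl}-2-oxoethyl acetate | I/C=C(/C)C1=CC(=O)[C@@](C)(O1)[C@@H](OC(C)=O)C=O | intermediate
25 | allylzinc bromide from 8 (ZnBr in place of bromine) | COC(=O)/C(C[Zn]Br)=C/CO[Si](C)(C)C(C)(C)C | intermediate
26 | methyl (3S,4S,5S)-5-acetoxy-3-{[(tert-butyldimethylsilyl)oxy]methyl}-4-hydroxy-5-{(2S)-5-[(Z)-1-iodoprop-1-en-2-yl]-2-methyl-3-oxo-2,3-dihydrofuran-2-yl}-2-methylidenepentanoate | I/C=C(/C)C1=CC(=O)[C@@](C)(O1)[C@@H](OC(C)=O)[C@@H](O)[C@H](CO[Si](C)(C)C(C)(C)C)C(=C)C(=O)OC | intermediate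
27 | methyl (3S,4S,5S)-5-acetoxy-3-{[(tert-butyldimethylsilyl)oxy]methyl}-5-{(2S)-5-[(Z)-1-iodoprop-1-en-2-yl]-2-methyl-3-oxo-2,3-dihydrofuran-2-yl}-4-(methacryloyloxy)-2-methylidenepentanoate | I/C=C(/C)C1=CC(=O)[C@@](C)(O1)[C@@H](OC(C)=O)[C@@H](OC(=O)C(C)=C)[C@H](CO[Si](C)(C)C(C)(C)C)C(=C)C(=O)OC | intermediate
28 | methyl (3S,4S,5S)-5-acetoxy-3-(hydroxymethyl)-5-{(2S)-5-[(Z)-1-iodoprop-1-en-2-yl]-2-methyl-3-oxo-2,3-dihydrofuran-2-yl}-4-(methacryloyloxy)-2-methylidenepentanoate | I/C=C(/C)C1=CC(=O)[C@@](C)(O1)[C@@H](OC(C)=O)[C@@H](OC(=O)C(C)=C)[C@H](CO)C(=C)C(=O)OC | intermediate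
29 | seco iodoalkene aldehyde, methyl (3R,4S,5S)-5-acetoxy-3-formyl-5-{(2S)-5-[(Z)-1-iodoprop-1-en-2-yl]-2-methyl-3-oxo-2,3-dihydrofuran-2-yl}-4-(methacryloyloxy)-2-methylidenepentanoate | I/C=C(/C)C1=CC(=O)[C@@](C)(O1)[C@@H](OC(C)=O)[C@@H](OC(=O)C(C)=C)[C@H](C=O)C(=C)C(=O)OC | intermediate
30 | alkenylchromium dichloride from 29 (CrCl2 on C5 in place of iodine, Z retained, trivalent chromium) | Cl[Cr](Cl)/C=C(/C)C1=CC(=O)[C@@](C)(O1)[C@@H](OC(C)=O)[C@@H](OC(=O)C(C)=C)[C@H](C=O)C(=C)C(=O)OC | intermediate
31 | macrocyclic C6 hydroxy acrylate ester (4Z,6R,7S,8S,9S,10S): ten-membered carbocycle bridged by the furanone oxygen, C6 hydroxyl, C7 methyl acrylate, C8 methacrylate, C9 acetate | C=C(C)C(=O)O[C@H]1[C@@H](C(=C)C(=O)OC)[C@H](O)/C=C(/C)C2=CC(=O)[C@@](C)(O2)[C@H]1OC(C)=O | intermediate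
32 | CNP0365569.2 (4Z,6R,7S,8S,9S,10S), the 6,12-lactone of 31 | C=C(C)C(=O)O[C@H]1[C@H]2C(=C)C(=O)O[C@@H]2/C=C(/C)C2=CC(=O)[C@@](C)(O2)[C@H]1OC(C)=O | target

Total step count: 19 steps.

Longest linear sequence: 15 steps (steps 5 to 19, from aldehyde 9); steps 1–2 feed step 11 and steps 3–4 feed step 14.

Steps most likely to fail

1. Step 18. The ring-closing addition may deliver the C6 hydroxyl with poor or reversed facial selectivity, because the outcome depends on the conformation of a strained medium ring in the transition state, and intermolecular addition may compete. The fallback sets out from 29 and returns at 31. The ring closure is run as before and taken on whatever its C6 outcome. The 6-epi alcohol F1, alone or mixed with 31, is oxidised with DMP to the macrocyclic C6 ketone F2. C6 is then set by reagent-controlled 1,2-reduction at −78 °C with catecholborane and the enantiomer of the 2-methyl-CBS-oxazaborolidine that delivers hydride to the Si face of the C6 carbonyl, which should give 31. The stereocentre is thus set by carbonyl reduction and no longer by the C–C bond formation.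

2. Step 14. The 1,2-induction from C9 may be low, or the 7,8-syn selectivity may erode because the allylzinc equilibrates. The zinc alkoxide may also lactonise onto the ester, or the C9 acetate may migrate to the new hydroxyl. The fallback sets out from 7 and 24 and returns at 26. Alcohol 7 is acetylated (Ac2O, pyridine) to allylic acetate F3. Copper-catalysed borylation with allylic transposition (B2pin2, CuCl, KOAc, DMF) gives the geometrically defined allylboronate F4, with the silyloxymethyl group cis to the borylmethyl group. Its Sc(OTf)3-catalysed addition to 24 in toluene at low temperature passes through a closed chair transition state, which ties the 7,8-syn relationship to the olefin geometry and keeps the attack anti to the C9 acetate. Neutral work-up should then give 26.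

3. Step 17. While the aldehyde is formed and handled, C7 may epimerise, the C11=C13 double bond may move into conjugation, or the C8 methacrylate may be lost by β-elimination. The fallback sets out from 24 and methyl acrylate 6 and returns at 29; it carries C6 at the aldehyde oxidation level from the allylation onwards, so that no oxidation is needed. Morita–Baylis–Hillman reaction of 6 with commercial 2,2-dimethoxyacetaldehyde (DABCO) gives hydroxy acetal F5. NBS and Me2S give the rearranged bromo acetal F6. Zinc allylation of 24 as in step 14 gives the C8 alcohol acetal F7, and methacryloyl chloride with i-Pr2NEt gives the methacrylate acetal F8. The dimethyl acetal is hydrolysed with LiBF4 in wet MeCN just before the ring closure, which should give 29; steps 16 and 17 are then not needed.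

Further compounds
F1 | step 18 | C6 epimer of 31 (4Z,6S,7S,8S,9S,10S) | C=C(C)C(=O)O[C@H]1[C@@H](C(=C)C(=O)OC)[C@@H](O)/C=C(/C)C2=CC(=O)[C@@](C)(O2)[C@H]1OC(C)=O
F2 | step 18 | macrocyclic C6 ketone (4Z,7R,8S,9S,10S) | C=C(C)C(=O)O[C@H]1[C@@H](C(=C)C(=O)OC)C(=O)/C=C(/C)C2=CC(=O)[C@@](C)(O2)[C@H]1OC(C)=O
F3 | step 14 | methyl 3-acetoxy-4-[(tert-butyldimethylsilyl)oxy]-2-methylidenebutanoate (racemic) | C=C(C(=O)OC)C(OC(C)=O)CO[Si](C)(C)C(C)(C)C
F4 | step 14 | methyl (E)-4-[(tert-butyldimethylsilyl)oxy]-2-[(4,4,5,5-tetramethyl-1,3,2-dioxaborolan-2-yl)methyl]but-2-enoate | COC(=O)/C(CB1OC(C)(C)C(C)(C)O1)=C/CO[Si](C)(C)C(C)(C)C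
F5 | step 17 | methyl 3-hydroxy-4,4-dimethoxy-2-methylidenebutanoate (racemic) | C=C(C(=O)OC)C(O)C(OC)OC
F6 | step 17 | methyl (Z)-2-(bromomethyl)-4,4-dimethoxybut-2-enoate | COC(=O)/C(CBr)=C/C(OC)OC
F7 | step 17 | C6 dimethyl acetal analogue of 26 (C8 hydroxyl free) | I/C=C(/C)C1=CC(=O)[C@@](C)(O1)[C@@H](OC(C)=O)[C@@H](O)[C@H](C(OC)OC)C(=C)C(=O)OC
F8 | step 17 | C6 dimethyl acetal analogue of 27 (C8 methacrylate) | I/C=C(/C)C1=CC(=O)[C@@](C)(O1)[C@@H](OC(C)=O)[C@@H](OC(=O)C(C)=C)[C@H](C(OC)OC)C(=C)C(=O)OC
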